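**Retrosynthetic overview**

1. Dodoviscin J ⇐ its 4'-O-MOM ether (MOM removed last); ring A is built last, on a finished ring B–ring C 4-pyranone.
2. Feature used: in ring A (C4a, C5, C6, C7, C8, C8a) the oxygenated carbons C5 and C7 are at the carbonyl oxidation level and alternate with the CH carbons C6 and C8. Ring A is therefore an acetyl group on C4a (C5–C6), a methyl group on C8a (C8) and one carbonate carbon (C7): cut C6–C7 and C7–C8 to a 5-acetyl-6-methyl-3-methoxy-2-aryl-4-pyranone and dimethyl carbonate.
3. Ring C ⇐ cut C4–C4a and O1–C8a: an aroyl(methoxy)ketene (released from a tert-butyl α-methoxy-β-keto ester) plus acetylacetone, whose symmetry removes any regiochemical question and delivers the pyranone at the correct oxidation level without a dehydrogenation.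
4. β-Keto ester ⇐ aldol addition of tert-butyl methoxyacetate to MOM-protected 5-prenylvanillin, then oxidation; prenyl group ⇐ Stille coupling on MOM-protected 5-iodovanillin.
5. Order of rings: ring B is bought, ring C closes in step 5, ring A in step 6.

Key step: step 6

Assumption: tert-butyl methoxyacetate is taken as a catalogue reagent; the aldol adduct of step 3 is carried on as the mixture of racemic diastereomers, since both of its stereocentres become sp2 carbons in steps 4 and 5 (the target has no stereocentre).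

**Route**

Step 1
Reactants: 1 5-iodovanillin (4-hydroxy-3-iodo-5-methoxybenzaldehyde); 2 chloromethyl methyl ether
Product: 3 3-iodo-5-methoxy-4-(methoxymethoxy)benzaldehyde
Conditions: MOMCl (1.5 equiv), i-Pr2NEt (2 equiv), CH2Cl2, 0 °C → rt
Reagents that add atoms: chloromethyl methyl ether, COCCl
Why: Williamson-type O-alkylation (MOM protection): the acidic para-formyl phenol is deprotonated by the amine and alkylated by the reactive α-chloro ether, while the aldehyde is untouched.

Step 2
Reactants: 3 3-iodo-5-methoxy-4-(methoxymethoxy)benzaldehyde; 4 tributyl(3-methylbut-2-en-1-yl)stannane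
Product: 5 3-methoxy-4-(methoxymethoxy)-5-(3-methylbut-2-en-1-yl)benzaldehyde
Conditions: Pd(PPh3)4 (5 mol%), DMF, 95 °C
Reagents that add atoms: tributyl(3-methylbut-2-en-1-yl)stannane, CCCC[Sn](CCCC)(CCCC)CC=C(C)C
Why: Stille coupling: oxidative addition of zerovalent palladium to the aryl iodide, transfer of the prenyl group from tin at its CH2 terminus and reductive elimination should give the linear prenylarene, and the aldehyde and MOM ether are inert to these neutral conditions.

Step 3
Reactants: 5 3-methoxy-4-(methoxymethoxy)-5-(3-methylbut-2-en-1-yl)benzaldehyde; 6 tert-butyl methoxyacetate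
Product: 7 tert-butyl 3-hydroxy-2-methoxy-3-[3-methoxy-4-(methoxymethoxy)-5-(3-methylbut-2-en-1-yl)phenyl]propanoate (racemic syn/anti mixture)
Conditions: LiN(i-Pr)2 (LDA, commercial solution, 1.2 equiv), THF, −78 °C; then 5; aq. NH4Cl
Reagents that add atoms: tert-butyl methoxyacetate, COCC(=O)OC(C)(C)C
Why: Aldol addition of the chelated lithium enolate of the α-alkoxy ester to a non-enolizable aromatic aldehyde at −78 °C; the two new stereocentres are left uncontrolled because both are erased in steps 4 and 5.

Step 4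
Reactants: 7 tert-butyl 3-hydroxy-2-methoxy-3-[3-methoxy-4-(methoxymethoxy)-5-(3-methylbut-2-en-1-yl)phenyl]propanoate
Product: 8 tert-butyl 2-methoxy-3-[3-methoxy-4-(methoxymethoxy)-5-(3-methylbut-2-en-1-yl)phenyl]-3-oxopropanoate (racemic)
Conditions: Dess–Martin periodinane (1.3 equiv), CH2Cl2, 0 °C → rt
Reagents that add atoms: none
Why: Dess–Martin oxidation of the secondary benzylic alcohol to the aryl ketone under near-neutral conditions that leave the prenyl alkene and the MOM acetal alone.

Step 5
Reactants: 8 tert-butyl 2-methoxy-3-[3-methoxy-4-(methoxymethoxy)-5-(3-methylbut-2-en-1-yl)phenyl]-3-oxopropanoate; 9 acetylacetone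
Product: 12 5-acetyl-3-methoxy-2-[3-methoxy-4-(methoxymethoxy)-5-(3-methylbut-2-en-1-yl)phenyl]-6-methyl-4H-pyran-4-one, via aroyl(methoxy)ketene 10 (not isolated), via open-chain tetraketone 11 (not isolated)
Conditions: acetylacetone (10 equiv), xylene, 140 °C, Dean–Stark trap charged with 4 Å molecular sieves
Reagents that add atoms: acetylacetone, CC(=O)CC(C)=O
Why: tert-Butyl β-keto esters lose tert-butanol on heating to give acylketenes, and 10 should be trapped at carbon by the enol of acetylacetone (the acylketene–1,3-dicarbonyl route to 3-acyl-4-pyranones, formally a hetero-Diels–Alder addition followed by dehydration); tetraketone 11 then cyclodehydrates across the aroyl and one acetyl carbonyl, and since the two acetyl groups are equivalent only pyranone 12 can result.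

Step 6
Reactants: 12 5-acetyl-3-methoxy-2-[3-methoxy-4-(methoxymethoxy)-5-(3-methylbut-2-en-1-yl)phenyl]-6-methyl-4H-pyran-4-one; 13 dimethyl carbonate
Product: 15 5,7-dihydroxy-3-methoxy-2-[3-methoxy-4-(methoxymethoxy)-5-(3-methylbut-2-en-1-yl)phenyl]-4H-chromen-4-one (4'-O-MOM dodoviscin J), via β-keto ester 14 (not isolated)
Conditions: LiN(i-Pr)2 (LDA, 2.2 equiv), THF, −78 → −30 °C; (MeO)2CO (1.1 equiv), −78 → 0 °C; LiN(SiMe3)2 (2.5 equiv), 0 °C → rt; aq. NH4Cl
Reagents that add atoms: dimethyl carbonate, COC(=O)OC
Why: Proposed new method: two equivalents of LDA should turn 12 into the cross-conjugated dianion (6-methyl deprotonated through the vinylogous C4 carbonyl, acetyl deprotonated as its enolate), whose more basic acetyl terminus attacks dimethyl carbonate to give β-keto ester 14 (bond C6–C7); LiN(SiMe3)2 then holds the keto ester and the C8 methylene deprotonated, and the C8 carbanion attacks the ester carbonyl in a Dieckmann-type Claisen closure (bond C7–C8) with loss of the second methoxide, four equivalents of base being consumed in all. The closest known reaction types are the carboxylation of ketone enolates with dialkyl carbonates, the lateral lithiation–acylation of 2-methyl-4-pyranones and 2-methylchromones, and the acylation–Dieckmann annulation of o-toluate anions to naphthalene-1,3-diols; the one-pot [5+1] version on a 3-acetyl-2-methyl-4-pyranone is untested. Ring A closes 6-exo-trig at the ester carbonyl, and the new cyclohexane-1,3-dione unit enolizes at once to the aromatic 5,7-diol (C5–OH hydrogen-bonded to C4=O), whose dilithium salt is the thermodynamic sink that pulls the reversible Claisen steps forward. No stereocentre is formed. The step needs carbon acylation to win over O-acylation and over addition of amide or methoxide to C2 and C8a of the pyranone: hindered amide bases, low temperature, the fully substituted ring carbons and the electron-rich dienolate form of the ring (no longer a Michael acceptor) should secure this, and any enol carbonate is returned by methoxide.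

Step 7
Reactants: 15 5,7-dihydroxy-3-methoxy-2-[3-methoxy-4-(methoxymethoxy)-5-(3-methylbut-2-en-1-yl)phenyl]-4H-chromen-4-one
Product: 16 dodoviscin J, 5,7-dihydroxy-2-[4-hydroxy-3-methoxy-5-(3-methylbut-2-en-1-yl)phenyl]-3-methoxy-4H-chromen-4-one
Conditions: HCl (2 M) in MeOH, 40 °C
Reagents that add atoms: none
Why: Acid-catalysed acetal exchange with methanol (MOM cleavage) should release the 4'-phenol; dilute acid at 40 °C is chosen so that the ortho-prenyl group does not add to the new phenol (chroman formation).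

**Compound list**

1 | 5-iodovanillin (4-hydroxy-3-iodo-5-methoxybenzaldehyde) | O=Cc1cc(I)c(O)c(OC)c1 | starting material
2 | chloromethyl methyl ether | COCCl | starting material
3 | 3-iodo-5-methoxy-4-(methoxymethoxy)benzaldehyde | O=Cc1cc(I)c(OCOC)c(OC)c1 | intermediate
4 | tributyl(3-methylbut-2-en-1-yl)stannane | CCCC[Sn](CCCC)(CCCC)CC=C(C)C | starting material
5 | 3-methoxy-4-(methoxymethoxy)-5-(3-methylbut-2-en-1-yl)benzaldehyde | O=Cc1cc(CC=C(C)C)c(OCOC)c(OC)c1 | intermediate
6 | tert-butyl methoxyacetate | COCC(=O)OC(C)(C)C | starting material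
7 | tert-butyl 3-hydroxy-2-methoxy-3-[3-methoxy-4-(methoxymethoxy)-5-(3-methylbut-2-en-1-yl)phenyl]propanoate (racemic syn/anti mixture) | CC(C)(C)OC(=O)C(OC)C(O)c1cc(CC=C(C)C)c(OCOC)c(OC)c1 | intermediate
8 | tert-butyl 2-methoxy-3-[3-methoxy-4-(methoxymethoxy)-5-(3-methylbut-2-en-1-yl)phenyl]-3-oxopropanoate (racemic) | CC(C)(C)OC(=O)C(OC)C(=O)c1cc(CC=C(C)C)c(OCOC)c(OC)c1 | intermediate
9 | acetylacetone (pentane-2,4-dione) | CC(=O)CC(C)=O | starting material
10 | 2-methoxy-3-[3-methoxy-4-(methoxymethoxy)-5-(3-methylbut-2-en-1-yl)phenyl]-3-oxoprop-1-en-1-one (aroyl(methoxy)ketene) | O=C=C(OC)C(=O)c1cc(CC=C(C)C)c(OCOC)c(OC)c1 | intermediate (not isolated)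
11 | 4-acetyl-2-methoxy-1-[3-methoxy-4-(methoxymethoxy)-5-(3-methylbut-2-en-1-yl)phenyl]hexane-1,3,5-trione (drawn as keto form) | CC(=O)C(C(C)=O)C(=O)C(OC)C(=O)c1cc(CC=C(C)C)c(OCOC)c(OC)c1 | intermediate (not isolated)
12 | 5-acetyl-3-methoxy-2-[3-methoxy-4-(methoxymethoxy)-5-(3-methylbut-2-en-1-yl)phenyl]-6-methyl-4H-pyran-4-one | CC(=O)c1c(C)oc(-c2cc(CC=C(C)C)c(OCOC)c(OC)c2)c(OC)c1=O | intermediate
13 | dimethyl carbonate | COC(=O)OC | starting material
14 | methyl 3-{5-methoxy-6-[3-methoxy-4-(methoxymethoxy)-5-(3-methylbut-2-en-1-yl)phenyl]-2-methyl-4-oxo-4H-pyran-3-yl}-3-oxopropanoate | COC(=O)CC(=O)c1c(C)oc(-c2cc(CC=C(C)C)c(OCOC)c(OC)c2)c(OC)c1=O | intermediate (not isolated)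
15 | 5,7-dihydroxy-3-methoxy-2-[3-methoxy-4-(methoxymethoxy)-5-(3-methylbut-2-en-1-yl)phenyl]-4H-chromen-4-one (4'-O-MOM dodoviscin J) | COCOc1c(OC)cc(-c2oc3cc(O)cc(O)c3c(=O)c2OC)cc1CC=C(C)C | intermediate
16 | dodoviscin J | COc1cc(-c2oc3cc(O)cc(O)c3c(=O)c2OC)cc(CC=C(C)C)c1O | target

**Step count**

Total step count: 7. Longest linear sequence: 7 steps (1 → 16).

**Steps most likely to fail**

1. Step 6 (proposed new method). The ring closure may stall at the deprotonated β-keto ester stage, because the ester carbonyl of a keto ester enolate is a poor electrophile. Methoxide or amide may instead open the pyranone ring, or the dianion may condense with a second molecule.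

   Fallback (sets out from 5, returns at 16), a Baker–Venkataraman construction of ring C on a ready-made ring A. Pinnick oxidation of aldehyde 5 (NaClO2, NaH2PO4, 2-methyl-2-butene, t-BuOH/H2O) would give 3-methoxy-4-(methoxymethoxy)-5-(3-methylbut-2-en-1-yl)benzoic acid F1. In parallel, Hoesch acylation of phloroglucinol with methoxyacetonitrile (ZnCl2, HCl, Et2O, 0 °C) gives the ketiminium chloride F2, hydrolysed in hot water to 2-methoxy-1-(2,4,6-trihydroxyphenyl)ethan-1-one F3. Bis-protection (MOMCl 2.2 equiv, i-Pr2NEt, CH2Cl2) leaves the chelated ortho hydroxyl free and gives 1-[2-hydroxy-4,6-bis(methoxymethoxy)phenyl]-2-methoxyethan-1-one F4. Esterification of F4 with F1 (EDC·HCl, DMAP, CH2Cl2) gives the aryl benzoate F5. Baker–Venkataraman rearrangement (KOH, pyridine, 50 °C) moves the aroyl group to the methoxy-bearing carbon and gives the 2-methoxy-1,3-diketone F6. HCl in MeOH at 50 °C then cyclodehydrates F6 and removes all three MOM ethers, arriving at target 16.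

2. Step 5. Ketene release from the α-methoxy ester may be slow, so that ester pyrolysis and decarboxylation to the aryl methoxymethyl ketone take over. The water formed in the ring closure may hydrolyse ketene not yet trapped, or acetylacetone may be acylated on oxygen without rearranging to carbon.

   Fallback (sets out from 5, returns at 12), a cinnamoyl route with later adjustment of the oxidation level. Horner–Wadsworth–Emmons olefination of 5 with methyl 2-(dimethoxyphosphoryl)-2-methoxyacetate (NaH, THF, 0 °C → rt) would give the methyl α-methoxycinnamate F7 as an E/Z mixture. Saponification (LiOH, THF/H2O) gives the α-methoxycinnamic acid F8. 1-Chloro-N,N,2-trimethylprop-1-en-1-amine in CH2Cl2 converts F8 under neutral conditions into the acid chloride F9. F9 C-acylates acetylacetone (MgCl2, pyridine, CH2Cl2, 0 °C) to the 3-(α-methoxycinnamoyl)pentane-2,4-dione F10. Et3N in EtOH at reflux should close the enol onto the enone by oxa-Michael addition to the 2,3-dihydro-4-pyranone F11. Dehydrogenation with IBX (DMSO, 70 °C) returns pyranone 12.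

3. Step 2. Transmetalation with allylic transposition may deliver the reverse-prenyl (1,1-dimethylallyl) isomer, and coupling next to the MOM ether may be slow enough for protodestannylation to compete.

   Fallback (sets out from 3, returns at 5), allylation then olefin cross-metathesis. Stille coupling of 3 with allyltributylstannane (Pd(PPh3)4, DMF, 90 °C), for which allylic transposition is degenerate, would give 3-methoxy-4-(methoxymethoxy)-5-(prop-2-en-1-yl)benzaldehyde F12. Cross-metathesis with a large excess of 2-methyl-2-butene (second-generation Grubbs catalyst RuCl2(=CHPh)(H2IMes)(PCy3), CH2Cl2, 40 °C) turns the allyl into the prenyl group and returns aldehyde 5.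

**Further compounds**

F1 | step 6 | 3-methoxy-4-(methoxymethoxy)-5-(3-methylbut-2-en-1-yl)benzoic acid | OC(=O)c1cc(CC=C(C)C)c(OCOC)c(OC)c1
F2 | step 6 | 2-methoxy-1-(2,4,6-trihydroxyphenyl)ethan-1-iminium chloride | COCC(=[NH2+])c1c(O)cc(O)cc1O.[Cl-]
F3 | step 6 | 2-methoxy-1-(2,4,6-trihydroxyphenyl)ethan-1-one | COCC(=O)c1c(O)cc(O)cc1O
F4 | step 6 | 1-[2-hydroxy-4,6-bis(methoxymethoxy)phenyl]-2-methoxyethan-1-one | COCC(=O)c1c(O)cc(OCOC)cc1OCOC
F5 | step 6 | 2-(2-methoxyacetyl)-3,5-bis(methoxymethoxy)phenyl 3-methoxy-4-(methoxymethoxy)-5-(3-methylbut-2-en-1-yl)benzoate | COCC(=O)c1c(OCOC)cc(OCOC)cc1OC(=O)c2cc(CC=C(C)C)c(OCOC)c(OC)c2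
F6 | step 6 | 1-[2-hydroxy-4,6-bis(methoxymethoxy)phenyl]-2-methoxy-3-[3-methoxy-4-(methoxymethoxy)-5-(3-methylbut-2-en-1-yl)phenyl]propane-1,3-dione | COCOc1cc(O)c(C(=O)C(OC)C(=O)c2cc(CC=C(C)C)c(OCOC)c(OC)c2)c(OCOC)c1
F7 | step 5 | methyl 2-methoxy-3-[3-methoxy-4-(methoxymethoxy)-5-(3-methylbut-2-en-1-yl)phenyl]prop-2-enoate (E/Z mixture) | COC(=O)C(OC)=Cc1cc(CC=C(C)C)c(OCOC)c(OC)c1
F8 | step 5 | 2-methoxy-3-[3-methoxy-4-(methoxymethoxy)-5-(3-methylbut-2-en-1-yl)phenyl]prop-2-enoic acid (E/Z mixture) | OC(=O)C(OC)=Cc1cc(CC=C(C)C)c(OCOC)c(OC)c1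
F9 | step 5 | 2-methoxy-3-[3-methoxy-4-(methoxymethoxy)-5-(3-methylbut-2-en-1-yl)phenyl]prop-2-enoyl chloride (E/Z mixture) | ClC(=O)C(OC)=Cc1cc(CC=C(C)C)c(OCOC)c(OC)c1
F10 | step 5 | 3-{2-methoxy-3-[3-methoxy-4-(methoxymethoxy)-5-(3-methylbut-2-en-1-yl)phenyl]prop-2-enoyl}pentane-2,4-dione (drawn as keto form) | CC(=O)C(C(C)=O)C(=O)C(OC)=Cc1cc(CC=C(C)C)c(OCOC)c(OC)c1
F11 | step 5 | 5-acetyl-3-methoxy-2-[3-methoxy-4-(methoxymethoxy)-5-(3-methylbut-2-en-1-yl)phenyl]-6-methyl-2,3-dihydro-4H-pyran-4-one (racemic cis/trans mixture) | CC(=O)C1=C(C)OC(c2cc(CC=C(C)C)c(OCOC)c(OC)c2)C(OC)C1=O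
F12 | step 2 | 3-methoxy-4-(methoxymethoxy)-5-(prop-2-en-1-yl)benzaldehyde | O=Cc1cc(CC=C)c(OCOC)c(OC)c1
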